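I have no constants for this flask, only two earlier runs, so I work from their readings. A solid substrate dissolves to starting material, which goes on in solution to intermediate and target and also turns into a dormant form.

| flask | solid substrate | remark | time |
|---|---|---|---|
| zeta | 17 mM | run made earlier |  |
| eta | 68 mM | run made earlier |  |
| flask | 34 mM |  | 5.0 h |

| run | time / h | target / % | solid substrate / % |
|---|---|---|---|
| zeta | 0.500 | 17 | 2 |
| zeta | 1.00 | 22 | 3 |
| zeta | 2.50 | 32 | 0 |
| zeta | 6.00 | 34 | 0 |
| eta | 1.50 | 17 | 19 |
| eta | 3.00 | 28 | 3 |
| eta | 5.00 | 35 | 2 |
| eta | 6.00 | 30 | 0 |

(each reading ± 2 percentage points)

- given per volume of solution although it is solid: solid substrate
- reactions considered so far: starting material <-> intermediate; intermediate <-> target; starting material <-> dormant form; solid substrate <-> starting material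
- at the start none of the solid substrate is in solution
- what has only dissolved of solid substrate counts as not reacted
- the reaction counts as stopped when no species that holds the solid substrate changes by six tenths of a point or more over the second half of the time

- which holds at 5.0 h: what has brought the reaction to rest, or that it has not come to rest (for what has run out or reacted, a solid counts together with what of it has only dissolved) (forward and back rates have come level / it is still moving / all of the solid substrate has reacted)
- how much target there is at 5.0 h, in percent of the solid substrate charged

I build the flask up one process at a time. First comes the chain in solution by itself. If its steps are first order and reversible, target ends at a set part of the charge whatever the loading, which is thermodynamic control in the usual term. The eta charge is 4.00 times the zeta charge, yet the last zeta reading, 34%, and the eta readings 35% and 30% average 33.0%. I call this mean of the late target readings the plateau share, p; as a reading it carries a scatter of 1.2 percentage points.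

Next I add the dissolving and replace its curve by its mean. Eta loses solid at 36.7 mM/h up to 1.50 h, so this flask dissolves its charge in about 0.926 h, well before 5.0 h. Zeta's first reading gives 33.3 mM/h, which makes that 1.02 h, a small error.

Last comes the rest. The dormant form has no readings, but whatever it holds at rest is already inside p. At 2.50 h zeta stands 1 point below p, and this flask dissolves later than zeta did. I therefore expect a gain above 0.6 of a point in the second half, though that gap is smaller than the scatter. I commit to p and to a flask still moving.

The forecast says it is still moving, with 33% of target, between 30% and 36%. Its ground is “the end is a balance, not exhaustion”.

At 5.0 h the flask holds 32.5% of target, and it is still moving.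

    starting material ⇌ intermediate (K = 2.40, k = 0.0251 /min)
    intermediate ⇌ target (K = 0.940, k = 0.120 /min)
    starting material ⇌ dormant form (K = 1.17, k = 0.0303 /min)
    solid substrate ⇌ starting material, rate k4*(cs4 - [starting material]) while solid is left; crystals form when [starting material] > cs4 (solubility = 17.0 mM, k = 0.227 /min)

Over the second half of the time the largest move among substrate, intermediate and product is 3.2 points, and the dormant form falls from 22.3% to 17.9%, against the limit of 0.6. The flask's target lies 0.50 points below p, inside p's scatter. The neighbour charged with 140 mM still has 32.2% as solid at 5.00 h. Applied to the part out of the solid, p gives 22.4%, and that neighbour holds 20.3% of target.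

Readings and results come from a simulation from invented constants.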